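The numbers in the tables are calculated for an exercise; the scatter is artificial.

Substrate cannot leave a flask without becoming something, yet maple at 12.0 h shows 5.00% of the charge as neither substrate nor target.

| flask | substrate | partner | transfer agent | initiator | remark | time |
|---|---|---|---|---|---|---|
| maple | 30 mM (fed, over 8.0 h) | 18 mM | 1.5 mM | 2.6 mM | run made earlier |  |
| oak | 30 mM (fed, over 8.0 h) | 59 mM | 1.5 mM | 2.6 mM | run made earlier |  |
| violet | 30 mM (fed, over 8.0 h) | 33.0 mM | 1.50 mM | 2.6 mM |  | 30 h |
| blue | 30 mM (fed, over 8.0 h) | 66.0 mM | 1.50 mM | 2.6 mM |  | 30 h |

| run | time / h | substrate / % | target / % |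
|---|---|---|---|
| maple | 1.00 | 11.8 | 0.4 |
| maple | 3.00 | 34.0 | 1.3 |
| maple | 5.00 | 58.1 | 2.8 |
| maple | 8.00 | 92.1 | 4.8 |
| maple | 12.0 | 86.1 | 8.9 |
| maple | 15.0 | 81.9 | 12.4 |
| oak | 1.33 | 14.4 | 1.8 |
| oak | 2.00 | 20.5 | 2.2 |
| oak | 3.00 | 32.5 | 3.1 |
| oak | 5.00 | 52.5 | 6.6 |
| oak | 10.0 | 76.1 | 19.7 |
| oak | 15.0 | 53.9 | 40.0 |

(scatter of a reading: 0.5 percentage points)
- part of the substrate that has reacted at the end, violet
- part of the substrate that has reacted at the end, blue
- what raising the concentration of partner from its lowest to its highest value here does to the part of the substrate that has reacted (changes below 5 percentage points count as none) (it rises / it falls / no change)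
- percentages count the whole charge, also what has not yet gone in

That gap is close to the 5.00% of the substrate charge that the transfer agent amounts to, so my reading is that the transfer agent takes up substrate one for one. Its loss rate g, gap times charge over time, then comes out at 0.125 mM h⁻¹ in maple and, at 10.0 h, 0.126 mM h⁻¹ in oak, which has 3.28 times the partner, so g does not follow partner. Dividing the charge of transfer agent by g from oak, whose gap at that reading is still below the transfer agent's share, gives the brake time τ, the hours a retardation period lasts at that loss, 11.9 h, and I take it to scale inversely with the initiator charge, the other charges held.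

Since τ ends before oak's last reading, I extrapolate from there, scaling rates with partner, in two ways. Taking oak's last stretch as first order gives 0.0690 h⁻¹, and with a substrate level of 71.7% interpolated for violet at 15.0 h, violet reaches 59.8% and blue, started from oak's level, 83.1%. Taking the stretch as a straight line gives violet 65.6%, which is 5.8 percentage points above the first figure, while on that line blue, from the same level of oak, reaches zero substrate in 10.9 h more, before the end. On blue they part, and the first-order way cheats: oak's target gain rose from 0.786 mM h⁻¹ to 1.22 mM h⁻¹ while substrate fell over the later stretch. So I commit to the line.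

The forecast gave 66% for violet and 91% for blue, and on raising the partner the answer it rises, calling the target curve “mildly autocatalytic”. The flask gives 62.3% for violet and 100% for blue, and on raising the partner the answer it rises, by 38 points.

    transfer agent + first chain carrier → side product + idle radical (kL = 32700 L mol⁻¹ s⁻¹)
    2 idle radical → ended radicals (k = 3.20 × 10⁸ L mol⁻¹ s⁻¹)
    initiator → 2 initiating radical (k = 0.0298 h⁻¹)
    2 first chain carrier → ended chains (k = 5.40 × 10⁸ L mol⁻¹ s⁻¹)
    substrate + second chain carrier → by-product + first chain carrier (k = 4.46 × 10⁶ L mol⁻¹ h⁻¹)
    partner + first chain carrier → target + second chain carrier (k = 6.97 × 10⁶ L mol⁻¹ h⁻¹)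
    partner + by-product ⇌ idle adduct, settled at all times (K = 16.0 L mol⁻¹)
    substrate + initiating radical → capped initiator + first chain carrier (k = 15000 L mol⁻¹ s⁻¹)

Transfer agent stands at 0% of its charge in violet and 0% in blue at the end, which fits a τ shorter than the run. For a neighbour flask, blue with 1.0 mM of initiator, τ scales to 31.0 h, longer than the run, and that flask ends with 22.6% of its transfer agent and 77.9% of the substrate unreacted.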